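**Plan**
- Retrosynthesis: the acetate and the ring C quinone go back to a 12,14-dimethoxyarene; C6=C7 goes back to a C7 ketone and C7–C8 is cut (Friedel–Crafts); then C2–C3 and C4–C5 are cut together; last the C5=C6 alkene (Wittig) and the C19–O ester bond.
- Enabling feature: C19 is tied through oxygen to C20 on quaternary C10, so ring A and the δ-lactone are one 3-oxabicyclo[3.3.1]nonan-2-one sharing C4, C5 and C10. A methacrylate (C3=C4, C18, C19) on the C20 oxygen therefore lies between a C2 radical on the C1–C2 arm and C5, the β-carbon of an enoate arm, with all three arms on C10.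
- Forward: arylacetate → allylated arylmalonate → prochiral 1,3-diol → desymmetrisation → enoate, methacrylate and iodoethyl arms → radical bicyclisation (ring A and lactone at once) → ring B by Friedel–Crafts acylation → 6,7-alkene → ring C to the acetoxyquinone.
- Stereochemistry: C10 from the catalytic desymmetrising benzoylation; C4 forced by the lactone bridge; C5 from the bicyclic transition state of the radical closure (H5 anti to C20, hence trans A/B).

Key step: step 11

Assumption: 4-isopropyl-3,5-dimethoxybenzaldehyde 1 (an intermediate of tapinarof manufacture) is taken as a catalogue compound, and the ProPhenol enantiomer that gives (S)-7 in step 5 is fixed by a test run, both enantiomers being available.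

**Route**

Step 1
Reactants: 1 4-isopropyl-3,5-dimethoxybenzaldehyde
Product: 2 2-(4-isopropyl-3,5-dimethoxyphenyl)acetonitrile
Conditions: TosMIC, t-BuOK, DME, −40 °C to rt; then MeOH, reflux
Reagents that add atoms: p-toluenesulfonylmethyl isocyanide (TosMIC), Cc1ccc(cc1)S(=O)(=O)C[N+]#[C-]
Why: Van Leusen reductive cyanation, in which the TosMIC anion adds to the aldehyde and methanolysis of the N-formyl intermediate with loss of sulfinate leaves the one-carbon-homologated nitrile.

Step 2
Reactants: 2 2-(4-isopropyl-3,5-dimethoxyphenyl)acetonitrile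
Product: 3 ethyl 2-(4-isopropyl-3,5-dimethoxyphenyl)acetate
Conditions: H2SO4, EtOH (95 %), reflux
Reagents that add atoms: ethanol, CCO; water, O
Why: Acid-catalysed alcoholysis of the nitrile (Pinner type) through the imidate should give the ester, the aryl ethers being inert.

Step 3
Reactants: 3 ethyl 2-(4-isopropyl-3,5-dimethoxyphenyl)acetate
Product: 5 diethyl 2-allyl-2-(4-isopropyl-3,5-dimethoxyphenyl)malonate, via sodium diethyl arylmalonate 4 (not isolated)
Conditions: NaH, (EtO)2CO, THF, reflux; then allyl bromide, DMF, rt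
Reagents that add atoms: diethyl carbonate, CCOC(=O)OCC; allyl bromide, C=CCBr
Why: Claisen-type C-ethoxycarbonylation gives the stabilised malonate anion, which is allylated in the same flask (malonic ester alkylation) to make the quaternary carbon that becomes C10.

Step 4
Reactants: 5 diethyl 2-allyl-2-(4-isopropyl-3,5-dimethoxyphenyl)malonate
Product: 6 2-allyl-2-(4-isopropyl-3,5-dimethoxyphenyl)propane-1,3-diol
Conditions: LiAlH4, THF, 0 °C to rt
Reagents that add atoms: none
Why: Hydride reduction of a non-enolisable disubstituted malonate should give the prochiral 1,3-diol and leave the isolated alkene alone.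

Step 5
Reactants: 6 2-allyl-2-(4-isopropyl-3,5-dimethoxyphenyl)propane-1,3-diol
Product: 7 (S)-2-(hydroxymethyl)-2-(4-isopropyl-3,5-dimethoxyphenyl)pent-4-en-1-yl benzoate
Conditions: ProPhenol ligand (10 mol %), Et2Zn (20 mol %), vinyl benzoate (5 equiv), toluene, −20 °C
Reagents that add atoms: vinyl benzoate, C=COC(=O)c1ccccc1
Why: Catalytic enantioselective desymmetrising acyl transfer with the dinuclear zinc ProPhenol catalyst differentiates the enantiotopic hydroxymethyl groups of a 2-aryl-2-alkyl-1,3-propanediol and so sets C10, the benzoate marking the future C20 oxygen.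

Step 6
Reactants: 7 (S)-2-(hydroxymethyl)-2-(4-isopropyl-3,5-dimethoxyphenyl)pent-4-en-1-yl benzoate
Product: 9 tert-butyl (R,E)-4-[(benzoyloxy)methyl]-4-(4-isopropyl-3,5-dimethoxyphenyl)hepta-2,6-dienoate, via aldehyde 8 (not isolated)
Conditions: Dess–Martin periodinane, CH2Cl2, rt; then Ph3P=CHCO2t-Bu, toluene, 90 °C
Reagents that add atoms: tert-butyl (triphenylphosphoranylidene)acetate, CC(C)(C)OC(=O)C=P(c1ccccc1)(c1ccccc1)c1ccccc1
Why: Dess–Martin oxidation gives a non-enolisable aldehyde that is used at once, so the benzoate cannot migrate and erode C10, and the Wittig reaction of the stabilised ylide should give the E-enoate (C5=C6–C7).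

Step 7
Reactants: 9 tert-butyl (R,E)-4-[(benzoyloxy)methyl]-4-(4-isopropyl-3,5-dimethoxyphenyl)hepta-2,6-dienoate
Product: 10 tert-butyl (R,E)-4-(hydroxymethyl)-4-(4-isopropyl-3,5-dimethoxyphenyl)hepta-2,6-dienoate
Conditions: K2CO3 (0.3 equiv), MeOH, 0 °C to rt
Reagents that add atoms: none
Why: Mild methanolysis (transesterification) should remove the benzoate and spare the hindered tert-butyl enoate, and the alkoxide cannot add to the enoate because only a four-membered ring would result.

Step 8
Reactants: 10 tert-butyl (R,E)-4-(hydroxymethyl)-4-(4-isopropyl-3,5-dimethoxyphenyl)hepta-2,6-dienoate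
Product: 11 tert-butyl (R,E)-4-(4-isopropyl-3,5-dimethoxyphenyl)-4-[(methacryloyloxy)methyl]hepta-2,6-dienoate
Conditions: methacryloyl chloride, Et3N, DMAP (cat.), CH2Cl2, 0 °C
Reagents that add atoms: methacryloyl chloride, CC(=C)C(=O)Cl
Why: DMAP-catalysed acylation of the neopentyl alcohol puts C3, C4, C18 and C19 on the C20 oxygen as the methacrylate.

Step 9
Reactants: 11 tert-butyl (R,E)-4-(4-isopropyl-3,5-dimethoxyphenyl)-4-[(methacryloyloxy)methyl]hepta-2,6-dienoate
Product: 13 tert-butyl (R,E)-6-hydroxy-4-(4-isopropyl-3,5-dimethoxyphenyl)-4-[(methacryloyloxy)methyl]hex-2-enoate, via aldehyde 12 (not isolated)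
Conditions: OsO4 (2 mol %), NaIO4, 2,6-lutidine, dioxane/H2O, rt; then NaBH4, MeOH, −20 °C
Reagents that add atoms: osmium tetroxide OsO4 (oxygen carrier), O=[Os](=O)(=O)=O; sodium periodate NaIO4 (terminal oxidant), [Na+].[O-]I(=O)(=O)=O
Why: Lemieux–Johnson cleavage, in which OsO4 should dihydroxylate the electron-rich monosubstituted alkene much faster than the two conjugated electron-poor ones, followed by borohydride reduction of the aldehyde only.

Step 10
Reactants: 13 tert-butyl (R,E)-6-hydroxy-4-(4-isopropyl-3,5-dimethoxyphenyl)-4-[(methacryloyloxy)methyl]hex-2-enoate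
Product: 14 tert-butyl (R,E)-6-iodo-4-(4-isopropyl-3,5-dimethoxyphenyl)-4-[(methacryloyloxy)methyl]hex-2-enoate
Conditions: I2, PPh3, imidazole, CH2Cl2, 0 °C to rt
Reagents that add atoms: iodine, II
Why: Appel-type iodination of the unhindered primary alcohol gives the radical precursor, placed after the ester exchange so that no alkoxide ever sits beside the iodide.

Step 11
Reactants: 14 tert-butyl (R,E)-6-iodo-4-(4-isopropyl-3,5-dimethoxyphenyl)-4-[(methacryloyloxy)methyl]hex-2-enoate
Product: 15 tert-butyl 2-[(1S,5R,9R)-5-(4-isopropyl-3,5-dimethoxyphenyl)-1-methyl-2-oxo-3-oxabicyclo[3.3.1]nonan-9-yl]acetate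
Conditions: (Me3Si)3SiH (1.5 equiv), AIBN (0.3 equiv), syringe pump over 10 h, benzene (2 mM in 14), 80 °C
Reagents that add atoms: none
Why: Iodine abstraction by the silyl radical gives the primary C2 radical, which adds 8-endo-trig to the CH2 terminus (C3) of the methacrylate on the C20 oxygen; the tertiary α-ester radical at C4 then closes 6-exo-trig across the eight-membered ring onto the enoate β-carbon C5 on the same quaternary C10, and the C6 α-ester radical takes hydrogen from the silane. The closest known type is a silane- or stannane-mediated tandem radical cyclisation in which an endo closure onto an acrylate is followed by a transannular exo closure (macrocyclisation–transannulation cascades and 8-endo lactone-forming cyclisations). Ring A and the δ-lactone arise together in the second event, each as a six-membered ring closed in the exo mode, the eight-membered lactone being only a transient ring. C4 is fixed by the tether, because C19 must end on the same face of ring A as C20 in the 3-oxabicyclo[3.3.1]nonan-2-one; C5 should be set by the chair–chair transition state in which the CH=CH–CO2t-Bu arm lies over the flatter lactone ring (one syn-axial hydrogen) and not over ring A (two), which puts H5 anti to C20; C10 is carried in from step 5. The step needs both cyclisations to outrun hydrogen transfer to the C2 and C4 radicals, which slow silane addition at high dilution and the gem-disubstitution at C10 should secure, and it needs attack at C3 and not C4 of the methacrylate, which the nucleophilic character of the alkyl radical and the free CH2 terminus secure.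

Step 12
Reactants: 15 tert-butyl 2-[(1S,5R,9R)-5-(4-isopropyl-3,5-dimethoxyphenyl)-1-methyl-2-oxo-3-oxabicyclo[3.3.1]nonan-9-yl]acetate
Product: 17 (4S,5R,10R)-12,14-dimethoxy-7-oxoabieta-8,11,13-trien-19,20-olide, via carboxylic acid 16 (not isolated)
Conditions: TFA, CH2Cl2, rt; concentrate; then (CF3CO)2O, CH2Cl2, 0 °C to rt
Reagents that add atoms: none
Why: Acidolysis of the tert-butyl ester and intramolecular Friedel–Crafts acylation through the mixed trifluoroacetic anhydride should close ring B at the arene carbon ortho and para to the two methoxy groups (the two ortho positions are equivalent), the trans A/B fusion following from C5 and C10.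

Step 13
Reactants: 17 (4S,5R,10R)-12,14-dimethoxy-7-oxoabieta-8,11,13-trien-19,20-olide
Product: 19 (4S,5R,10R)-12,14-dimethoxyabieta-6,8,11,13-tetraen-19,20-olide, via benzylic alcohol 18 (not isolated)
Conditions: NaBH4, MeOH/THF, 0 °C; then TsOH·H2O (5 mol %), toluene, 50 °C
Reagents that add atoms: none
Why: Borohydride should reduce the aryl ketone but not the δ-lactone, and the electron-rich benzylic alcohol loses water under mild acid (E1 dehydration) to the 6,7-alkene, quaternary C10 ruling out aromatisation.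

Step 14
Reactants: 19 (4S,5R,10R)-12,14-dimethoxyabieta-6,8,11,13-tetraen-19,20-olide
Product: 20 (4S,5R,10R)-12,14-dihydroxyabieta-6,8,11,13-tetraen-19,20-olide
Conditions: BBr3 (5 equiv), CH2Cl2, −78 to 0 °C; then H2O
Reagents that add atoms: none
Why: Lewis-acid cleavage of both aryl methyl ethers with BBr3, which normally spares aryl-conjugated alkenes at low temperature, while the neopentyl C20–O bond of the lactone resists bromide.

Step 15
Reactants: 20 (4S,5R,10R)-12,14-dihydroxyabieta-6,8,11,13-tetraen-19,20-olide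
Product: 21 (4S,5R,10R)-12-hydroxy-11,14-dioxoabieta-6,8,12-trien-19,20-olide
Conditions: (KO3S)2NO (Fremy's salt, 2.5 equiv), KH2PO4 buffer, acetone/H2O, 0 °C to rt
Reagents that add atoms: potassium nitrosodisulfonate, [K+].[K+].[O]N(S(=O)(=O)[O-])S(=O)(=O)[O-]
Why: Teuber oxidation of the resorcinol at the only free ring position C11, para to the C14 hydroxyl and ortho to the C12 hydroxyl, should give the 2-hydroxy-1,4-benzoquinone.

Step 16
Reactants: 21 (4S,5R,10R)-12-hydroxy-11,14-dioxoabieta-6,8,12-trien-19,20-olide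
Product: 22 (4S,5R,10R)-12-acetoxy-11,14-dioxoabieta-6,8,12-trien-19,20-olide (target)
Conditions: Ac2O, pyridine, CH2Cl2, 0 °C to rt
Reagents that add atoms: acetic anhydride, CC(=O)OC(C)=O
Why: O-Acetylation of the acidic hydroxyquinone (a vinylogous acid) under mild base, which leaves the γ-hydrogen at C5 untouched.

**Compound list**

1 | 4-isopropyl-3,5-dimethoxybenzaldehyde | COc1cc(C=O)cc(OC)c1C(C)C | starting material
2 | 2-(4-isopropyl-3,5-dimethoxyphenyl)acetonitrile | COc1cc(CC#N)cc(OC)c1C(C)C | intermediate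
3 | ethyl 2-(4-isopropyl-3,5-dimethoxyphenyl)acetate | CCOC(=O)Cc1cc(OC)c(C(C)C)c(OC)c1 | intermediate
4 | sodium enolate of diethyl 2-(4-isopropyl-3,5-dimethoxyphenyl)malonate | [Na+].CCOC(=O)[C-](C(=O)OCC)c1cc(OC)c(C(C)C)c(OC)c1 | intermediate (not isolated)
5 | diethyl 2-allyl-2-(4-isopropyl-3,5-dimethoxyphenyl)malonate | CCOC(=O)C(CC=C)(C(=O)OCC)c1cc(OC)c(C(C)C)c(OC)c1 | intermediate
6 | 2-allyl-2-(4-isopropyl-3,5-dimethoxyphenyl)propane-1,3-diol | OCC(CO)(CC=C)c1cc(OC)c(C(C)C)c(OC)c1 | intermediate
7 | (S)-2-(hydroxymethyl)-2-(4-isopropyl-3,5-dimethoxyphenyl)pent-4-en-1-yl benzoate | COc1cc(cc(OC)c1C(C)C)[C@@](COC(=O)c1ccccc1)(CC=C)CO | intermediate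
8 | (R)-2-formyl-2-(4-isopropyl-3,5-dimethoxyphenyl)pent-4-en-1-yl benzoate | COc1cc(cc(OC)c1C(C)C)[C@@](COC(=O)c1ccccc1)(CC=C)C=O | intermediate (not isolated)
9 | tert-butyl (R,E)-4-[(benzoyloxy)methyl]-4-(4-isopropyl-3,5-dimethoxyphenyl)hepta-2,6-dienoate | COc1cc(cc(OC)c1C(C)C)[C@@](COC(=O)c1ccccc1)(CC=C)/C=C/C(=O)OC(C)(C)C | intermediate
10 | tert-butyl (R,E)-4-(hydroxymethyl)-4-(4-isopropyl-3,5-dimethoxyphenyl)hepta-2,6-dienoate | COc1cc(cc(OC)c1C(C)C)[C@@](CO)(CC=C)/C=C/C(=O)OC(C)(C)C | intermediate
11 | tert-butyl (R,E)-4-(4-isopropyl-3,5-dimethoxyphenyl)-4-[(methacryloyloxy)methyl]hepta-2,6-dienoate | COc1cc(cc(OC)c1C(C)C)[C@@](COC(=O)C(C)=C)(CC=C)/C=C/C(=O)OC(C)(C)C | intermediate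
12 | tert-butyl (R,E)-4-(4-isopropyl-3,5-dimethoxyphenyl)-4-[(methacryloyloxy)methyl]-6-oxohex-2-enoate | COc1cc(cc(OC)c1C(C)C)[C@@](COC(=O)C(C)=C)(CC=O)/C=C/C(=O)OC(C)(C)C | intermediate (not isolated)
13 | tert-butyl (R,E)-6-hydroxy-4-(4-isopropyl-3,5-dimethoxyphenyl)-4-[(methacryloyloxy)methyl]hex-2-enoate | COc1cc(cc(OC)c1C(C)C)[C@@](COC(=O)C(C)=C)(CCO)/C=C/C(=O)OC(C)(C)C | intermediate
14 | tert-butyl (R,E)-6-iodo-4-(4-isopropyl-3,5-dimethoxyphenyl)-4-[(methacryloyloxy)methyl]hex-2-enoate | COc1cc(cc(OC)c1C(C)C)[C@@](COC(=O)C(C)=C)(CCI)/C=C/C(=O)OC(C)(C)C | intermediate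
15 | tert-butyl 2-[(1S,5R,9R)-5-(4-isopropyl-3,5-dimethoxyphenyl)-1-methyl-2-oxo-3-oxabicyclo[3.3.1]nonan-9-yl]acetate | COc1cc(cc(OC)c1C(C)C)[C@]13CCC[C@](C)(C(=O)OC1)[C@@H]3CC(=O)OC(C)(C)C | intermediate
16 | 2-[(1S,5R,9R)-5-(4-isopropyl-3,5-dimethoxyphenyl)-1-methyl-2-oxo-3-oxabicyclo[3.3.1]nonan-9-yl]acetic acid | COc1cc(cc(OC)c1C(C)C)[C@]13CCC[C@](C)(C(=O)OC1)[C@@H]3CC(=O)O | intermediate (not isolated)
17 | (4S,5R,10R)-12,14-dimethoxy-7-oxoabieta-8,11,13-trien-19,20-olide (C19 carbonyl, C20 oxygen) | COc1c(C(C)C)c(OC)c2c(c1)[C@]13CCC[C@](C)(C(=O)OC1)[C@@H]3CC2=O | intermediate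
18 | (4S,5R,10R)-7-hydroxy-12,14-dimethoxyabieta-8,11,13-trien-19,20-olide (both C7 epimers) | COc1c(C(C)C)c(OC)c2c(c1)[C@]13CCC[C@](C)(C(=O)OC1)[C@@H]3CC2O | intermediate (not isolated)
19 | (4S,5R,10R)-12,14-dimethoxyabieta-6,8,11,13-tetraen-19,20-olide | COc1c(C(C)C)c(OC)c2c(c1)[C@]13CCC[C@](C)(C(=O)OC1)[C@@H]3C=C2 | intermediate
20 | (4S,5R,10R)-12,14-dihydroxyabieta-6,8,11,13-tetraen-19,20-olide | Oc1c(C(C)C)c(O)c2c(c1)[C@]13CCC[C@](C)(C(=O)OC1)[C@@H]3C=C2 | intermediate
21 | (4S,5R,10R)-12-hydroxy-11,14-dioxoabieta-6,8,12-trien-19,20-olide | OC1=C(C(C)C)C(=O)C2=C(C1=O)[C@]13CCC[C@](C)(C(=O)OC1)[C@@H]3C=C2 | intermediate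
22 | (4S,5R,10R)-12-acetoxy-11,14-dioxoabieta-6,8,12-trien-19,20-olide | CC(=O)OC1=C(C(C)C)C(=O)C2=C(C1=O)[C@]13CCC[C@](C)(C(=O)OC1)[C@@H]3C=C2 | target

**Totals**

Total step count: 16. Longest linear sequence: 16 steps (1 to 22).

**Steps most likely to fail**

1. Step 11. Hydrogen transfer to the C2 radical may outrun the slow eight-membered ring closure, or C4 may attack the other face of the enoate and give the cis A/B isomer. The fallback sets out from alcohol 10 and comes back at 15, making the two bonds in separate, known steps. Esterification of 10 with 2-methylbut-3-enoic acid (EDC·HCl, DMAP cat., CH2Cl2, 0 °C) should give the 2-methylbut-3-enoate ester F1, as both epimers at the ester α-carbon, which is deprotonated later. Ring-closing metathesis of its allyl and vinyl groups with the second-generation Grubbs catalyst RuCl2(=CHPh)(H2IMes)(PCy3) in dilute CH2Cl2 at 40 °C should close the eight-membered unsaturated lactone F2 and make the C2–C3 bond as a Z-alkene, the hindered enoate staying out of the metathesis. LiN(SiMe3)2 in THF at −78 °C should give the lactone enolate, which adds across the ring to C5 of the enoate (intramolecular Michael addition) to give the bicyclic alkene F3, with C4 again fixed by the bridge. Hydrogenation (H2, Pd/C, EtOAc) saturates C2=C3 and delivers 15.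

2. Step 5. The two hydroxymethyl groups on a quaternary carbon may be differentiated with low enantioselectivity, or benzoate migration may erode it. The fallback sets out from diol 6 and comes back at 10, replacing the catalytic desymmetrisation by a separation of diastereomers. Monoacylation of 6 with (1S)-(−)-camphanic chloride (1 equiv, Et3N, DMAP cat., CH2Cl2, −20 °C) should give the (S)-configured monocamphanate F4 and its (R)-configured diastereomer F5. These are separated by chromatography or crystallisation, and F5 is returned to 6 with K2CO3 in MeOH. Dess–Martin oxidation of F4 gives the camphanate aldehyde F6, Wittig reaction with Ph3P=CHCO2t-Bu gives the camphanate enoate F7, and methanolysis (K2CO3, MeOH) gives 10.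

3. Step 14. The strong Lewis acid may cause oligomerisation of the electron-rich cyclic styrene, or cleavage of the hindered ethers may stay incomplete. The fallback sets out from ketone 17 and comes back at 21, doing the first demethylation before the alkene exists and the second on the quinone. BCl3 (CH2Cl2, −78 to 0 °C) should remove only the C14 methyl group, whose oxygen chelates boron together with the C7 carbonyl, to give the 14-hydroxy-12-methoxy ketone F8. NaBH4 (MeOH, 0 °C) then gives the benzylic alcohol F9, and TsOH (cat., toluene, 50 °C) gives the phenolic styrene F10. Teuber oxidation of this monophenol with (KO3S)2NO should give the 12-methoxyquinone F11. Its vinylogous methyl ester is cleaved with BBr3 (1.2 equiv, CH2Cl2, −78 °C) to give 21.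

**Further compounds**

F1 | step 11 | tert-butyl (R,E)-4-(4-isopropyl-3,5-dimethoxyphenyl)-4-{[(2-methylbut-3-enoyl)oxy]methyl}hepta-2,6-dienoate (both epimers at the acyl α-carbon) | COc1cc(cc(OC)c1C(C)C)[C@@](COC(=O)C(C)C=C)(CC=C)/C=C/C(=O)OC(C)(C)C
F2 | step 11 | tert-butyl (E)-3-[(7R,4Z)-7-(4-isopropyl-3,5-dimethoxyphenyl)-3-methyl-2-oxo-3,6,7,8-tetrahydro-2H-oxocin-7-yl]acrylate (both C3 epimers of the oxocine) | COc1cc(cc(OC)c1C(C)C)[C@]2(COC(=O)C(C)C=CC2)/C=C/C(=O)OC(C)(C)C
F3 | step 11 | tert-butyl 2-[(1S,5R,9R)-5-(4-isopropyl-3,5-dimethoxyphenyl)-1-methyl-2-oxo-3-oxabicyclo[3.3.1]non-7-en-9-yl]acetate | COc1cc(cc(OC)c1C(C)C)[C@]13CC=C[C@](C)(C(=O)OC1)[C@@H]3CC(=O)OC(C)(C)C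
F4 | step 5 | (S)-2-(hydroxymethyl)-2-(4-isopropyl-3,5-dimethoxyphenyl)pent-4-en-1-yl (1S,4R)-camphanate | COc1cc(cc(OC)c1C(C)C)[C@@](COC(=O)[C@@]23CC[C@@](C)(C(=O)O2)C3(C)C)(CC=C)CO
F5 | step 5 | (R)-2-(hydroxymethyl)-2-(4-isopropyl-3,5-dimethoxyphenyl)pent-4-en-1-yl (1S,4R)-camphanate | COc1cc(cc(OC)c1C(C)C)[C@](COC(=O)[C@@]23CC[C@@](C)(C(=O)O2)C3(C)C)(CC=C)CO
F6 | step 5 | (R)-2-formyl-2-(4-isopropyl-3,5-dimethoxyphenyl)pent-4-en-1-yl (1S,4R)-camphanate | COc1cc(cc(OC)c1C(C)C)[C@@](COC(=O)[C@@]23CC[C@@](C)(C(=O)O2)C3(C)C)(CC=C)C=O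
F7 | step 5 | tert-butyl (R,E)-4-{[(1S,4R)-camphanoyloxy]methyl}-4-(4-isopropyl-3,5-dimethoxyphenyl)hepta-2,6-dienoate | COc1cc(cc(OC)c1C(C)C)[C@@](COC(=O)[C@@]23CC[C@@](C)(C(=O)O2)C3(C)C)(CC=C)/C=C/C(=O)OC(C)(C)C
F8 | step 14 | (4S,5R,10R)-14-hydroxy-12-methoxy-7-oxoabieta-8,11,13-trien-19,20-olide | COc1c(C(C)C)c(O)c2c(c1)[C@]13CCC[C@](C)(C(=O)OC1)[C@@H]3CC2=O
F9 | step 14 | (4S,5R,10R)-7,14-dihydroxy-12-methoxyabieta-8,11,13-trien-19,20-olide (both C7 epimers) | COc1c(C(C)C)c(O)c2c(c1)[C@]13CCC[C@](C)(C(=O)OC1)[C@@H]3CC2O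
F10 | step 14 | (4S,5R,10R)-14-hydroxy-12-methoxyabieta-6,8,11,13-tetraen-19,20-olide | COc1c(C(C)C)c(O)c2c(c1)[C@]13CCC[C@](C)(C(=O)OC1)[C@@H]3C=C2
F11 | step 14 | (4S,5R,10R)-12-methoxy-11,14-dioxoabieta-6,8,12-trien-19,20-olide | COC1=C(C(C)C)C(=O)C2=C(C1=O)[C@]13CCC[C@](C)(C(=O)OC1)[C@@H]3C=C2
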